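**Plan**

- Retrosynthesis: the five ring–CH2–ring bridges are cut first (A/B, then E/F, then C/D, then B/C and D/E), then the butyryl C–C bond on ring F, and finally ring F itself at C(OH)–C(CH3) and C(CH2 arm)–C(O).
- Enabling feature: ring F is a benzene whose six carbons carry OH, CH3, OH, CH2 arm, OH and butyryl, with oxygen and carbon substituents strictly alternating. Its C(CH3)–C(O) pair is a CH3–C≡C–O unit, and the other four carbons are a 3-oxygenated cyclobutenone with the CH2 arm on C2; the cyclobutenone CH2 becomes the carbon that later takes the butyryl group.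
- Forward order: ring F is built first by benzannulation, acylated at its last CH and unmasked as a methoxymethyl-phloroglucinol (a quinone methide precursor). Rings B–E come from 2',4',6'-trihydroxybutyrophenone by two Mannich base/quinone methide unions (monomer to dimer, dimer to tetramer). Ring F is joined to ring E, and ring A (the same ketone, gem-dimethylated) is attached last through a Mannich base on ring B.
- Stereochemistry: the target has no stereocentre, so nothing has to be set.

Key step: step 4

Remark: ring A is an enolised triketone that tautomerises freely; it is written in the enol form of the target SMILES, each quinone methide is written as one tautomer, and all phenol/enol tautomers are treated as the same compound.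

**Route**

Step 1
Reactants: 1 propyne
Product: 4 1-(triisopropylsiloxy)prop-1-yne, via lithium propynide 2 (not isolated), via lithium propynolate 3 (not isolated)
Conditions: n-BuLi, THF, −78 °C; LiOOtBu [t-BuOOH, LiN(SiMe3)2], −78 → 0 °C; iPr3SiOTf, −78 → 0 °C
Reagents that add atoms: tert-butyl hydroperoxide (oxygen donor, used as LiOOtBu), CC(C)(C)OO; triisopropylsilyl trifluoromethanesulfonate, CC(C)[Si](OS(=O)(=O)C(F)(F)F)(C(C)C)C(C)C
Why: Oxidation of a lithium acetylide with lithium tert-butylperoxide is the established route to lithium ynolates, and the bulky silyl triflate should trap the ynolate on oxygen to give a stable siloxyalkyne (acetylide oxidation followed by O-silylation).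

Step 2
Reactants: 5 3-methoxyprop-1-yne
Product: 8 3-methoxy-1-(triisopropylsiloxy)prop-1-yne, via lithium 3-methoxypropynide 6 (not isolated), via lithium 3-methoxypropynolate 7 (not isolated)
Conditions: n-BuLi, THF, −78 °C; LiOOtBu [t-BuOOH, LiN(SiMe3)2], −78 → 0 °C; iPr3SiOTf, −78 → 0 °C
Reagents that add atoms: tert-butyl hydroperoxide (oxygen donor, used as LiOOtBu), CC(C)(C)OO; triisopropylsilyl trifluoromethanesulfonate, CC(C)[Si](OS(=O)(=O)C(F)(F)F)(C(C)C)C(C)C
Why: The same acetylide oxidation and O-silylation should apply, since the propargylic methyl ether is inert to the base and methoxide is too poor a leaving group to be expelled from the ynolate at low temperature.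

Step 3
Reactants: 8 3-methoxy-1-(triisopropylsiloxy)prop-1-yne; 9 acetyl chloride
Product: 11 2-(methoxymethyl)-3-(triisopropylsiloxy)cyclobut-2-en-1-one, via ketene 10 (not isolated)
Conditions: Et3N, Et2O, AcCl added slowly, 0 °C → rt
Reagents that add atoms: none
Why: Ketene released by dehydrochlorination of acetyl chloride should undergo the polar [2+2] cycloaddition typical of ynol ethers, the alkyne carbon remote from oxygen bonding to the ketene carbonyl carbon, which places the CH2OMe arm on C2 and the siloxy group on C3 of the cyclobutenone.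

Step 4
Reactants: 11 2-(methoxymethyl)-3-(triisopropylsiloxy)cyclobut-2-en-1-one; 4 1-(triisopropylsiloxy)prop-1-yne
Product: 16 4-(methoxymethyl)-2-methyl-3,5-bis(triisopropylsiloxy)phenol, via vinylketene 12 (not isolated), via vinylcyclobutenone adduct 13 (not isolated), via dienylketene 14 (not isolated), via cyclohexadienone 15 (not isolated)
Conditions: 4 (1.5 equiv), toluene, sealed tube, 110 → 145 °C
Reagents that add atoms: none
Why: Thermal 4-electron electrocyclic opening of 11 gives vinylketene 12, which adds siloxyalkyne 4 in a [2+2] to give 13; 4-electron opening of 13 and 6-electron electrocyclic closure of dienylketene 14 (bond between the ketene carbon and the terminal CH2, the mode by which ring F closes) give dienone 15, which tautomerises to phenol 16. This is the Danheiser benzannulation of a cyclobutenone with a siloxyalkyne, applied to a 3-siloxycyclobutenone so that a phloroglucinol pattern results instead of a resorcinol pattern. The new bonds are C(OH)–C(CH3) and C(CH2OMe)–C(OSi), and the ring is completed by re-joining the former carbonyl and CH2 carbons of 11. No stereocentre survives, because the quaternary carbon of 13 becomes sp2 on ring opening. The only selectivity needed is the regiochemistry of the [2+2], which is secured by polarity: the methyl-bearing alkyne carbon attacks the ketene carbonyl carbon, so CH3 ends up next to the new OH and the siloxy carbon next to the arm carbon. Ring opening of 13 is reversible, so material should funnel through the rotamer of 14 that can close, and the ether and silyl ethers should tolerate neutral heating.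

Step 5
Reactants: 16 4-(methoxymethyl)-2-methyl-3,5-bis(triisopropylsiloxy)phenol
Product: 17 1-(methoxymethoxy)-4-(methoxymethyl)-2-methyl-3,5-bis(triisopropylsiloxy)benzene
Conditions: MOMCl, iPr2NEt, CH2Cl2, 0 °C → rt
Reagents that add atoms: chloromethyl methyl ether, COCCl
Why: Williamson-type O-alkylation of the one free, unhindered phenol installs a methoxymethyl ether that serves as the directing group for the next step.

Step 6
Reactants: 17 1-(methoxymethoxy)-4-(methoxymethyl)-2-methyl-3,5-bis(triisopropylsiloxy)benzene
Product: 19 1-[2-(methoxymethoxy)-5-(methoxymethyl)-3-methyl-4,6-bis(triisopropylsiloxy)phenyl]butan-1-one, via aryllithium 18 (not isolated)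
Conditions: s-BuLi, TMEDA, THF, −78 °C; PrC(O)N(OMe)Me, −78 → −20 °C; aq. NH4Cl
Reagents that add atoms: N-methoxy-N-methylbutanamide, CCCC(=O)N(C)OC
Why: Directed ortho-metalation by the methoxymethoxy group can only occur at the single remaining ring CH, and acylation of the aryllithium with the N-methoxy-N-methylamide should stop at the ketone through the chelated tetrahedral adduct, the low temperature holding back migration of the neighbouring silyl group.

Step 7
Reactants: 19 1-[2-(methoxymethoxy)-5-(methoxymethyl)-3-methyl-4,6-bis(triisopropylsiloxy)phenyl]butan-1-one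
Product: 21 1-[2,4,6-trihydroxy-3-(methoxymethyl)-5-methylphenyl]butan-1-one, via bisphenol 20 (not isolated)
Conditions: HF·pyridine, THF, 0 °C → rt; then HCl, MeOH, 40 °C
Reagents that add atoms: none
Why: Fluoride cleaves the two aryl silyl ethers and methanolic acid then cleaves the methoxymethyl acetal, while the benzylic methyl ether is preserved because methanol as solvent returns any benzylic cation to the same ether (desilylation followed by acetal solvolysis).

Step 8
Reactants: 22 1-(2,4,6-trihydroxyphenyl)butan-1-one (2',4',6'-trihydroxybutyrophenone)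
Product: 23 1-[3-(dimethylaminomethyl)-2,4,6-trihydroxyphenyl]butan-1-one
Conditions: 22 (3 equiv), CH2=NMe2+ I− (1 equiv, slow addition), MeCN–THF, 0 °C → rt; aq. NaHCO3; acid–base extraction
Reagents that add atoms: dimethylmethyleneiminium iodide, C=[N+](C)C.[I-]
Why: Mannich aminomethylation of the electron-rich phloroglucinol ring with the preformed iminium salt is fast at 0 °C, and slow addition of the salt to an excess of 22 should hold the reaction at the mono-Mannich base, which its basic nitrogen allows to be separated from recovered 22.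

Step 9
Reactants: 23 1-[3-(dimethylaminomethyl)-2,4,6-trihydroxyphenyl]butan-1-one; 22 1-(2,4,6-trihydroxyphenyl)butan-1-one
Product: 25 bis(3-butanoyl-2,4,6-trihydroxyphenyl)methane, via monomer quinone methide 24 (not isolated)
Conditions: 22 (3 equiv), dioxane, 70 °C, N2 sweep, slow addition of 23
Reagents that add atoms: none
Why: Thermal loss of dimethylamine from the ortho-hydroxybenzylamine (retro-Mannich) should give quinone methide 24, which the excess of 22 captures at a free ring carbon in a Friedel–Crafts (vinylogous Michael) alkylation with re-aromatisation, closing the CH2 bridge without alkali.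

Step 10
Reactants: 25 bis(3-butanoyl-2,4,6-trihydroxyphenyl)methane
Product: 26 1-{3-[(3-butanoyl-2,4,6-trihydroxyphenyl)methyl]-5-(dimethylaminomethyl)-2,4,6-trihydroxyphenyl}butan-1-one
Conditions: 25 (2.5 equiv), CH2=NMe2+ I− (1 equiv, slow addition), MeCN–THF, 0 °C → rt; aq. NaHCO3; acid–base extraction
Reagents that add atoms: dimethylmethyleneiminium iodide, C=[N+](C)C.[I-]
Why: The same Mannich aminomethylation takes one of the two equivalent free ring carbons of the symmetric dimer, and the excess of 25 (recovered and used in the next step) should limit the reaction to one ring.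

Step 11
Reactants: 26 1-{3-[(3-butanoyl-2,4,6-trihydroxyphenyl)methyl]-5-(dimethylaminomethyl)-2,4,6-trihydroxyphenyl}butan-1-one; 25 bis(3-butanoyl-2,4,6-trihydroxyphenyl)methane
Product: 28 bis{3-butanoyl-5-[(3-butanoyl-2,4,6-trihydroxyphenyl)methyl]-2,4,6-trihydroxyphenyl}methane (linear tetramer of rings B–E), via dimer quinone methide 27 (not isolated)
Conditions: 25 (3 equiv), dioxane, 70 °C, N2 sweep, slow addition of 26
Reagents that add atoms: none
Why: Retro-Mannich loss of dimethylamine should give quinone methide 27 on the inner ring, and its Friedel–Crafts (vinylogous Michael) capture by a free ring carbon of a second dimer forms the C/D bridge, the excess of 25 keeping the product at the tetramer.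

Step 12
Reactants: 21 1-[2,4,6-trihydroxy-3-(methoxymethyl)-5-methylphenyl]butan-1-one; 28 linear tetramer of rings B–E
Product: 30 pentamer of rings B–F (free CH on ring B), via ring F quinone methide 29 (not isolated)
Conditions: 28 (3 equiv), PPTS (10 mol%), dioxane, 80 °C, slow addition of 21
Reagents that add atoms: none
Why: Acid-assisted loss of methanol from the ortho-hydroxybenzyl ether should give quinone methide 29, which is captured by a free ring CH of 28 in a Friedel–Crafts (vinylogous Michael) alkylation, the two ends of 28 being equivalent and its excess favouring mono-alkylation.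

Step 13
Reactants: 30 pentamer of rings B–F
Product: 31 pentamer of rings B–F carrying a dimethylaminomethyl group on the formerly free carbon of ring B
Conditions: CH2=NMe2+ I− (1.05 equiv), MeCN–THF, 0 °C → rt; aq. NaHCO3
Reagents that add atoms: dimethylmethyleneiminium iodide, C=[N+](C)C.[I-]
Why: Mannich aminomethylation with the preformed iminium salt should take place at the only unsubstituted, phenol-activated ring carbon of the pentamer, that of ring B.

Step 14
Reactants: 22 1-(2,4,6-trihydroxyphenyl)butan-1-one
Product: 32 2-butanoyl-3,5-dihydroxy-4,4-dimethylcyclohexa-2,5-dien-1-one (butyrylfilicinic acid, ring A)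
Conditions: NaOMe (3.2 equiv), MeI (2.2 equiv), MeOH, 0 °C → rt; dil. HCl
Reagents that add atoms: iodomethane, CI
Why: Twofold C-methylation of the phloroglucinol polyanion at one ring carbon (alkylative dearomatisation) is the classical conversion of acylphloroglucinols into acylfilicinic acids.

Step 15
Reactants: 31 pentamer Mannich base; 32 2-butanoyl-3,5-dihydroxy-4,4-dimethylcyclohexa-2,5-dien-1-one
Product: 34 CNP0309827.0 (hexamer of rings A–F), via ring B quinone methide 33 (not isolated)
Conditions: 32 (1.1 equiv), dioxane, 60 °C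
Reagents that add atoms: none
Why: Thermal loss of dimethylamine from the ortho-hydroxybenzylamine (retro-Mannich) should give quinone methide 33, which the acidic, strongly nucleophilic enol carbon of 32 captures by Michael addition, closing the last CH2 bridge without alkali.

**Compound list**

1 | propyne | CC#C | starting material
2 | lithium propynide | CC#[C-].[Li+] | intermediate
3 | lithium propynolate | CC#C[O-].[Li+] | intermediate
4 | 1-(triisopropylsiloxy)prop-1-yne | CC#CO[Si](C(C)C)(C(C)C)C(C)C | intermediate
5 | 3-methoxyprop-1-yne (methyl propargyl ether) | COCC#C | starting material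
6 | lithium 3-methoxypropynide | COCC#[C-].[Li+] | intermediate
7 | lithium 3-methoxypropynolate | COCC#C[O-].[Li+] | intermediate
8 | 3-methoxy-1-(triisopropylsiloxy)prop-1-yne | COCC#CO[Si](C(C)C)(C(C)C)C(C)C | intermediate
9 | acetyl chloride | CC(Cl)=O | starting material
10 | ketene | C=C=O | intermediate
11 | 2-(methoxymethyl)-3-(triisopropylsiloxy)cyclobut-2-en-1-one | COCC1=C(O[Si](C(C)C)(C(C)C)C(C)C)CC1=O | intermediate
12 | 2-(methoxymethyl)-3-(triisopropylsiloxy)buta-1,3-dien-1-one (vinylketene) | COCC(=C=O)C(=C)O[Si](C(C)C)(C(C)C)C(C)C | intermediate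
13 | 4-(methoxymethyl)-2-methyl-3-(triisopropylsiloxy)-4-[1-(triisopropylsiloxy)ethenyl]cyclobut-2-en-1-one (racemic) | COCC1(C(=C)O[Si](C(C)C)(C(C)C)C(C)C)C(=O)C(C)=C1O[Si](C(C)C)(C(C)C)C(C)C | intermediate
14 | 4-(methoxymethyl)-2-methyl-3,5-bis(triisopropylsiloxy)hexa-1,3,5-trien-1-one, ketene and siloxyvinyl groups cis on the central double bond (dienylketene) | O=C=C(C)/C(O[Si](C(C)C)(C(C)C)C(C)C)=C(COC)\C(=C)O[Si](C(C)C)(C(C)C)C(C)C | intermediate
15 | 4-(methoxymethyl)-2-methyl-3,5-bis(triisopropylsiloxy)cyclohexa-2,4-dien-1-one | COCC1=C(O[Si](C(C)C)(C(C)C)C(C)C)CC(=O)C(C)=C1O[Si](C(C)C)(C(C)C)C(C)C | intermediate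
16 | 4-(methoxymethyl)-2-methyl-3,5-bis(triisopropylsiloxy)phenol | COCc1c(O[Si](C(C)C)(C(C)C)C(C)C)cc(O)c(C)c1O[Si](C(C)C)(C(C)C)C(C)C | intermediate
17 | 1-(methoxymethoxy)-4-(methoxymethyl)-2-methyl-3,5-bis(triisopropylsiloxy)benzene | COCc1c(O[Si](C(C)C)(C(C)C)C(C)C)cc(OCOC)c(C)c1O[Si](C(C)C)(C(C)C)C(C)C | intermediate
18 | [2-(methoxymethoxy)-5-(methoxymethyl)-3-methyl-4,6-bis(triisopropylsiloxy)phenyl]lithium | COCc1c(O[Si](C(C)C)(C(C)C)C(C)C)c([Li])c(OCOC)c(C)c1O[Si](C(C)C)(C(C)C)C(C)C | intermediate
19 | 1-[2-(methoxymethoxy)-5-(methoxymethyl)-3-methyl-4,6-bis(triisopropylsiloxy)phenyl]butan-1-one | CCCC(=O)c1c(OCOC)c(C)c(O[Si](C(C)C)(C(C)C)C(C)C)c(COC)c1O[Si](C(C)C)(C(C)C)C(C)C | intermediate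
20 | 1-[4,6-dihydroxy-2-(methoxymethoxy)-5-(methoxymethyl)-3-methylphenyl]butan-1-one | CCCC(=O)c1c(OCOC)c(C)c(O)c(COC)c1O | intermediate
21 | 1-[2,4,6-trihydroxy-3-(methoxymethyl)-5-methylphenyl]butan-1-one | CCCC(=O)c1c(O)c(C)c(O)c(COC)c1O | intermediate
22 | 1-(2,4,6-trihydroxyphenyl)butan-1-one | CCCC(=O)c1c(O)cc(O)cc1O | starting material
23 | 1-[3-(dimethylaminomethyl)-2,4,6-trihydroxyphenyl]butan-1-one | CCCC(=O)c1c(O)cc(O)c(CN(C)C)c1O | intermediate
24 | 2-butanoyl-3,5-dihydroxy-6-methylidenecyclohexa-2,4-dien-1-one (monomer quinone methide) | C=C1C(=O)C(C(=O)CCC)=C(O)C=C1O | intermediate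
25 | bis(3-butanoyl-2,4,6-trihydroxyphenyl)methane | CCCC(=O)c1c(O)cc(O)c(Cc2c(O)cc(O)c(C(=O)CCC)c2O)c1O | intermediate
26 | 1-{3-[(3-butanoyl-2,4,6-trihydroxyphenyl)methyl]-5-(dimethylaminomethyl)-2,4,6-trihydroxyphenyl}butan-1-one | CCCC(=O)c1c(O)c(CN(C)C)c(O)c(Cc2c(O)cc(O)c(C(=O)CCC)c2O)c1O | intermediate
27 | 2-butanoyl-4-[(3-butanoyl-2,4,6-trihydroxyphenyl)methyl]-3,5-dihydroxy-6-methylidenecyclohexa-2,4-dien-1-one (dimer quinone methide) | CCCC(=O)C1=C(O)C(Cc2c(O)cc(O)c(C(=O)CCC)c2O)=C(O)C(=C)C1=O | intermediate
28 | bis{3-butanoyl-5-[(3-butanoyl-2,4,6-trihydroxyphenyl)methyl]-2,4,6-trihydroxyphenyl}methane (linear tetramer of rings B–E) | CCCC(=O)c1c(O)cc(O)c(Cc2c(O)c(Cc3c(O)c(Cc4c(O)cc(O)c(C(=O)CCC)c4O)c(O)c(C(=O)CCC)c3O)c(O)c(C(=O)CCC)c2O)c1O | intermediate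
29 | 2-butanoyl-3,5-dihydroxy-4-methyl-6-methylidenecyclohexa-2,4-dien-1-one (ring F quinone methide) | C=C1C(=O)C(C(=O)CCC)=C(O)C(C)=C1O | intermediate
30 | pentamer of rings B–F: four CH2-linked 3-butanoyl-2,4,6-trihydroxyphenyl units ending in the 3-butanoyl-2,4,6-trihydroxy-5-methylphenyl ring F, one free CH on ring B | CCCC(=O)c1c(O)cc(O)c(Cc2c(O)c(Cc3c(O)c(Cc4c(O)c(Cc5c(O)c(C)c(O)c(C(=O)CCC)c5O)c(O)c(C(=O)CCC)c4O)c(O)c(C(=O)CCC)c3O)c(O)c(C(=O)CCC)c2O)c1O | intermediate
31 | pentamer 30 with CH2NMe2 on the formerly free carbon of ring B | CCCC(=O)c1c(O)c(CN(C)C)c(O)c(Cc2c(O)c(Cc3c(O)c(Cc4c(O)c(Cc5c(O)c(C)c(O)c(C(=O)CCC)c5O)c(O)c(C(=O)CCC)c4O)c(O)c(C(=O)CCC)c3O)c(O)c(C(=O)CCC)c2O)c1O | intermediate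
32 | 2-butanoyl-3,5-dihydroxy-4,4-dimethylcyclohexa-2,5-dien-1-one | CCCC(=O)C1=C(O)C(C)(C)C(O)=CC1=O | intermediate
33 | ring B quinone methide of the pentamer (exocyclic CH2 on ring B next to a ring C=O) | CCCC(=O)C1=C(O)C(Cc2c(O)c(Cc3c(O)c(Cc4c(O)c(Cc5c(O)c(C)c(O)c(C(=O)CCC)c5O)c(O)c(C(=O)CCC)c4O)c(O)c(C(=O)CCC)c3O)c(O)c(C(=O)CCC)c2O)=C(O)C(=C)C1=O | intermediate
34 | CNP0309827.0 (hexamer of rings A–F) | CCCC(=O)C1=C(O)C(C)(C)C(O)=C(Cc2c(O)c(Cc3c(O)c(Cc4c(O)c(Cc5c(O)c(Cc6c(O)c(C)c(O)c(C(=O)CCC)c6O)c(O)c(C(=O)CCC)c5O)c(O)c(C(=O)CCC)c4O)c(O)c(C(=O)CCC)c3O)c(O)c(C(=O)CCC)c2O)C1=O | target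

**Totals**

Total step count: 15.
Longest linear sequence: 9 steps (steps 2, 3, 4, 5, 6, 7, 12, 13, 15).

**Steps most likely to fail**

Step 4. The 3-siloxy group stabilises cyclobutenone 11 as a vinylogous ester, so its electrocyclic opening may be slow. Rearrangement of the siloxyalkyne to a silylketene, ketene oligomerisation or loss of the silyl enol ether could then outrun the [2+2] capture. The fallback leaves the benzannulation and makes the ring F electrophile by classical arene chemistry. It sets out from 22: mono-C-methylation with one equivalent each of MeI and NaOMe in MeOH should give 1-(2,4,6-trihydroxy-3-methylphenyl)butan-1-one F1. Aminomethylation of its one free ring carbon with dimethylmethyleneiminium iodide should give 1-[3-(dimethylaminomethyl)-2,4,6-trihydroxy-5-methylphenyl]butan-1-one F2. Heating F2 with an excess of tetramer 28 in dioxane (loss of dimethylamine, quinone methide capture) rejoins the route at 30.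

Step 12. The tetramer 28 has two equivalent free positions and is likely to be poorly soluble. Alkylation at both ends, or ipso attack of the quinone methide with acid-promoted exchange of methylene bridges, could give chain-length mixtures. The fallback builds the chain in two smaller unions and sets out from 21 and dimer 25. Compound 21 and a large excess of the soluble dimer 25 (PPTS, dioxane) should give the trimer of rings D–F, 1-{3-[(3-butanoyl-2,4,6-trihydroxyphenyl)methyl]-5-[(3-butanoyl-2,4,6-trihydroxy-5-methylphenyl)methyl]-2,4,6-trihydroxyphenyl}butan-1-one F3. Aminomethylation of its one free ring carbon with dimethylmethyleneiminium iodide should give the Mannich base of the trimer F4. Heating F4 with an excess of 25 then adds rings B and C and rejoins the route at 30.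

Step 15. The bridge next to ring A is the one most prone to retro-Michael cleavage and re-addition. Under heat and the dimethylamine set free, exchange of this bridge could give the symmetrical ring A dimer and chain-length mixtures. The fallback moves the leaving group to ring A, where elimination needs no heating, and sets out from 32. Aminomethylation of 32 with dimethylmethyleneiminium iodide should give 2-butanoyl-6-(dimethylaminomethyl)-3,5-dihydroxy-4,4-dimethylcyclohexa-2,5-dien-1-one F5. F5 loses dimethylamine at room temperature to the exocyclic enone, which is captured by the free ring B carbon of pentamer 30 (31 is bypassed) in AcOH-buffered dioxane at room temperature. This rejoins the route at 34.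

**Further compounds**

F1 | step 4 | 1-(2,4,6-trihydroxy-3-methylphenyl)butan-1-one | CCCC(=O)c1c(O)cc(O)c(C)c1O
F2 | step 4 | 1-[3-(dimethylaminomethyl)-2,4,6-trihydroxy-5-methylphenyl]butan-1-one | CCCC(=O)c1c(O)c(C)c(O)c(CN(C)C)c1O
F3 | step 12 | trimer of rings D–F with one free CH on ring D | CCCC(=O)c1c(O)cc(O)c(Cc2c(O)c(Cc3c(O)c(C)c(O)c(C(=O)CCC)c3O)c(O)c(C(=O)CCC)c2O)c1O
F4 | step 12 | trimer of rings D–F with CH2NMe2 on ring D | CCCC(=O)c1c(O)c(CN(C)C)c(O)c(Cc2c(O)c(Cc3c(O)c(C)c(O)c(C(=O)CCC)c3O)c(O)c(C(=O)CCC)c2O)c1O
F5 | step 15 | 2-butanoyl-6-(dimethylaminomethyl)-3,5-dihydroxy-4,4-dimethylcyclohexa-2,5-dien-1-one | CCCC(=O)C1=C(O)C(C)(C)C(O)=C(CN(C)C)C1=O
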